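All runs were generated by integration with constants of no real substance, noise included.

**The draw.** You get no rate constants for this flask, so you build your own from the dusk run.

- dusk: solid substrate 1.1 M; reagent 1.98 M; run made earlier
- flask: solid substrate 2.2 M; reagent 1.98 M; time 15 min

dusk run (percent of the solid substrate charged)

| time / min | solid substrate / % | mono adduct / % |
|---|---|---|
| 0.667 | 99.3 | 0.2 |
| 1.33 | 98.4 | 0 |
| 2.50 | 97.2 | 0.3 |
| 5.00 | 94.3 | 1.6 |
| 10.0 | 89.0 | 3.3 |

(standard deviation of a reading: 0.3 percentage points)

- given per volume of solution although it is solid: solid substrate
- what was read earlier has a scatter of 0.3 percentage points, one standard deviation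
- at the start none of the solid substrate is in solution

- solid substrate at 15 min, in percent of the solid substrate charged (only what is still solid)
- mono adduct at 15 min, in percent of the solid substrate charged
- other mono adduct at 15 min, in percent of the solid substrate charged
- bis adduct at 15 min, in percent of the solid substrate charged

In the dusk run the solid fell to 89.0% by 10.0 min. Counted in molar terms, that gives the molar draw, the solid lost per minute, of 0.0121 M/min.

**Lower bound.** Suppose the solid decays as a first-order lag, with the same time constant at any charge. The dusk reading gives 85.8 min. So this flask keeps 84.0% at 15 min.

**Upper bound.** Suppose instead that the draw stays fixed whatever the charge, which is zero order in the solid. Then this flask loses 0.181 M from 2.2 M, and 91.8% stays solid.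

**My choice.** The dusk run cannot separate these two. My own guess is that the pace belongs to the solution, not to the charge, so my own figure is the upper bound, 91.8%.

**The forecast.** It differs from my choice: it gives 85.5% solid, inside my bracket and 1.5 percentage points above my lower bound, with a range of 83% to 92%, plus 4.2% mono adduct, 5% other mono adduct and 1% bis adduct, and it says “I lean towards area control”.

**The result.** This flask gives 92.3% solid, 0.50 points above my upper bound, with 3.06% mono adduct, 1.22% other mono adduct and 0.976% bis adduct.

    starting material + reagent → mono adduct (k = 0.00130 /M/s)
    starting material + reagent → other mono adduct (k = 8.90 × 10⁻⁴ /M/s)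
    reagent + other mono adduct → bis adduct (k = 0.00110 /M/s)
    reagent + mono adduct → bis adduct (k = 3.40 × 10⁻⁵ /M/s)
    2 reagent → homo dimer (k = 1.00 × 10⁻⁴ /M/s)
    solid substrate ⇌ starting material, rate k6*(cs6 - [starting material]) while solid is left; crystals form when [starting material] > cs6 (solubility = 0.350 M, k = 6.00 × 10⁻⁴ /s)

**Neighbour flask.** This flask lost 0.169 M of solid, against the 0.181 M the draw predicts. Now take a neighbour charged with 0.55 M of solid, a quarter of this flask's charge, with the reagent and the time held. The same draw leaves it 67.0% solid. The neighbour holds 69.3%. Its loss in molar terms is 0.169 M.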